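Locants (seco-eudesmane): C1 side-chain CH2O, C2, C3, C4 side-chain CH (methyl C15), C5 ring alkene carbon bearing the chain, C6 CH–O-isobutyrate, C7/C8 lactone fusion (O on C8), C9 ring CH2, C10 ring alkene carbon bearing methyl C14, C11/C12/C13 lactone α-carbon, carbonyl, methylene. α is the ring face of C8–O and C11, β that of C6–O.
Cuts, in order: C11=C13 (phosphonate olefination) and the two isobutyrate C–O bonds. Then C3–C4, with C1–C10 restored (retro oxy-Cope). Then C7–C11 and O8–C12 (phosphonoacetate tethered over a C6–C7 oxirane), C1–C2 (vinyl) and C4–C5 (ethyl). Last, C5–C6 and C9–C10 (Diels–Alder).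
Enabling feature: with C1 at the aldehyde level, side chain and carbocycle contain O=C1–C2–C3–C4–C5=C10. This is a δ,ε-unsaturated carbonyl whose alkene is the tetrasubstituted ring double bond, i.e. the oxy-Cope retron. C4 and C5=C10 can therefore both come from a throw-away quaternary C10 (methyl plus 1-hydroxyallyl) next to a C5 ethylidene.
Forward order of rings: carbocycle (cycloaddition), temporary C1(=O)–O–C8 bridged γ-lactone (iodolactonisation), C6–C7 oxirane, reductive release of the bridge, permanent cis-fused γ-lactone (oxirane opening). The [3,3] shift then carries C1–C3 from C10 to C4, and the methylene comes last.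
Stereochemistry: C10 comes from the catalytic asymmetric cycloaddition. It then places C8–O (α), the oxirane and hence C6–O (β, anti to the bridge), and C11 on C7 (α, anti opening by the C8-tethered carbanion). Together with the (Z)-ethylidene it also sets C4 (S, suprafacial transfer). C1, C10 and C11 are erased later.
Key step: step 14

Assumption: the sense of induction in step 1 is taken from the usual formyl C–H···O binding model, which pairs the (R)-diphenylprolinol-derived catalyst with the (R)-aldehyde; centres that are erased later (the C5 carbinol, the lactol carbon, C1 and C11) are carried as mixtures and left undefined in the SMILES.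

Step 1
Reactants: 1 methacrolein; 2 buta-1,3-diene
Product: 3 (R)-1-methylcyclohex-3-ene-1-carbaldehyde (quaternary C10, CHO = C1 on the α face, ring alkene C7=C8)
Conditions: (R)-tetrahydro-1-(2-methylphenyl)-3,3-diphenyl-1H,3H-pyrrolo[1,2-c][1,3,2]oxazaborole (10 mol %), (CF3SO2)2NH (10 mol %), CH2Cl2, −78 to −40 °C
Reagents that add atoms: none
Why: Enantioselective Diels–Alder reaction under a protonated oxazaborolidine: the s-trans enal is held on boron, a catalyst phenyl group covers one face of its C=C, and the diene adds to the free face to set quaternary C10 as R.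

Step 2
Reactants: 3 (R)-1-methylcyclohex-3-ene-1-carbaldehyde
Product: 4 (R)-1-methylcyclohex-3-ene-1-carboxylic acid
Conditions: NaClO2, NaH2PO4, 2-methylbut-2-ene, t-BuOH/H2O, 0 °C to rt
Reagents that add atoms: sodium chlorite, [Na+].[O-]Cl=O
Why: Pinnick oxidation turns the non-enolisable neopentyl aldehyde into the acid, the scavenger alkene protects the ring alkene from HOCl, and C10 is untouched.

Step 3
Reactants: 4 (R)-1-methylcyclohex-3-ene-1-carboxylic acid
Product: 5 (1R,4R,5R)-4-iodo-1-methyl-6-oxabicyclo[3.2.1]octan-7-one (C1 carboxyl bridged to C8–O on the α face, iodine on C7 β)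
Conditions: I2, KI, NaHCO3, CH2Cl2/H2O, 0 °C to rt, dark
Reagents that add atoms: iodine, II
Why: Iodolactonisation: the carboxylate can reach only the α face and opens the β iodonium ion at C8 in the five-membered mode, so C8–O ends cis to C1 and trans to C7–I.

Step 4
Reactants: 5 iodolactone
Product: 6 (1R,5R)-1-methyl-6-oxabicyclo[3.2.1]oct-3-en-7-one (C6=C7 alkene)
Conditions: 1,8-diazabicyclo[5.4.0]undec-7-ene (DBU), toluene, 90 °C
Reagents that add atoms: none
Why: E2 elimination: the axial C7–I bond is antiperiplanar only to the α hydrogen on C6, and loss of the bridgehead C8–H would need a bridgehead alkene, so only the C6=C7 alkene can form.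

Step 5
Reactants: 6 unsaturated bridged lactone
Product: 7 2-hydroxy-1-methyl-6-oxabicyclo[3.2.1]oct-3-en-7-one (C5 carbinol, OH expected β, C6=C7 retained)
Conditions: SeO2, 1,4-dioxane, 100 °C
Reagents that add atoms: selenium dioxide, O=[Se]=O
Why: Riley allylic hydroxylation: the ene step can take a hydrogen only from C5 while selenium binds C7, and the following [2,3] shift returns oxygen to C5 and the alkene to C6=C7, so the regiochemistry is fixed by mechanism and the carbinol configuration does not matter.

Step 6
Reactants: 7 allylic alcohol
Product: 8 (1S,5R)-1-methyl-6-oxabicyclo[3.2.1]oct-3-ene-2,7-dione (C5 ketone conjugated with C6=C7)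
Conditions: Dess–Martin periodinane, CH2Cl2, 0 °C to rt
Reagents that add atoms: none
Why: Dess–Martin oxidation of a secondary allylic alcohol under neutral conditions, which spare the non-enolisable β-keto lactone and converge any enone already formed in step 5.

Step 7
Reactants: 8 bridged enone
Product: 9 3,4-epoxy-1-methyl-6-oxabicyclo[3.2.1]octane-2,7-dione (C5 ketone, C6–C7 oxirane on the β face, anti to the lactone bridge)
Conditions: t-BuOOH (decane), DBU, CH2Cl2, 0 °C
Reagents that add atoms: tert-butyl hydroperoxide, CC(C)(C)OO
Why: Weitz–Scheffer nucleophilic epoxidation: t-BuOO− adds to C7 on the open β face, anti to the axial C8–O bond and away from the two-atom bridge, and the enolate closes the oxirane on that face, fixing C6–O as β.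

Step 8
Reactants: 9 epoxy keto lactone; 10 ethylmagnesium bromide
Product: 11 2-ethyl-2-hydroxy-3,4-epoxy-1-methyl-6-oxabicyclo[3.2.1]octan-7-one (tertiary C5 carbinol, either epimer; oxirane β)
Conditions: anhydrous CeCl3, THF, −78 °C; aq. NH4Cl at −78 °C
Reagents that add atoms: ethylmagnesium bromide 10, CC[Mg]Br
Why: Organocerium 1,2-addition: the weakly basic, oxophilic ethylcerium species attacks the hindered non-enolisable ketone faster than lactone or oxirane and suppresses β-hydride reduction, and the new carbinol centre disappears in step 9.

Step 9
Reactants: 11 tertiary carbinol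
Product: 13 (Z)-2-ethylidene-3,4-epoxy-1-methyl-6-oxabicyclo[3.2.1]octan-7-one (CH3-15 on the C6 side and vinylic H on the C10 side; oxirane β), via Burgess sulfamate ester 12 (not isolated)
Conditions: Burgess reagent (MeO2C–N(−)–SO2–N(+)Et3), toluene, 60 °C
Reagents that add atoms: none
Why: Burgess syn-elimination: C10 has no hydrogen and loss of C6–H would give a methyleneoxirane, so only a C4 hydrogen can leave, and the eclipsed transition state with CH3-15 over the oxirane CH (C6) beats the one with it over quaternary C10 and its in-plane methyl, giving the (Z)-alkene, which is also the more stable isomer (a Wittig ethylidenation is avoided because it tends to put the methyl beside the bulkier flank).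

Step 10
Reactants: 13 (Z)-ethylidene epoxy lactone
Product: 14 bridged lactol, (Z)-2-ethylidene-3,4-epoxy-1-methyl-6-oxabicyclo[3.2.1]octan-7-ol (anomer mixture)
Conditions: i-Bu2AlH (1.1 equiv), CH2Cl2, −78 °C; aq. KNaC4H4O6
Reagents that add atoms: none
Why: Partial lactone reduction with i-Bu2AlH: the tetrahedral aluminium hemiacetal persists at −78 °C, so reduction stops at the lactol and the vinyl oxirane is left alone.

Step 11
Reactants: 14 bridged lactol; 15 vinylmagnesium bromide
Product: 17 epoxy diol: cyclohexane with C10 bearing CH3 (β) and 1-hydroxyallyl (α; C1 epimers), C8–OH α, C6–C7 oxirane β, (Z)-ethylidene on C5, via ring-opened aldehyde alkoxide 16 (not isolated)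
Conditions: THF, −78 to −30 °C; aq. NH4Cl at −30 °C
Reagents that add atoms: vinylmagnesium bromide 15, C=C[Mg]Br
Why: Grignard addition to a lactol through its open hydroxy aldehyde: one equivalent deprotonates, the non-enolisable neopentyl aldehyde takes up vinyl, and the cold magnesium alkoxide at O8 does not trigger Payne migration of the oxirane; both C1 epimers are useful.

Step 12
Reactants: 17 epoxy diol; 18 diethylphosphonoacetic acid
Product: 19 C8 (diethoxyphosphoryl)acetate of the epoxy diol (C1–OH free)
Conditions: N,N'-dicyclohexylcarbodiimide, 4-dimethylaminopyridine (5 mol %), CH2Cl2, −10 to 0 °C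
Reagents that add atoms: diethylphosphonoacetic acid 18, OC(=O)CP(=O)(OCC)OCC
Why: Steglich esterification, chemoselective for the unhindered ring carbinol C8–OH over the neopentyl C1–OH beside quaternary C10.

Step 13
Reactants: 19 C8 phosphonoacetate
Product: 20 oxy-Cope precursor: cis-fused α-(diethoxyphosphoryl)-γ-lactone (C8–O α, C7–C11 α; C11 epimers), C6–OH β, (Z)-ethylidene on C5, C10 bearing CH3 (β) and 1-hydroxyallyl (α)
Conditions: LiCl, DBU, MeCN, 0 °C to rt
Reagents that add atoms: none
Why: Proposed new method: lithium-assisted soft deprotonation ionises only the phosphonoacetate CH2, and the carbanion, held on the α face by the O8 ester tether, attacks neighbouring C7 from the rear of the β C7–O bond (5-exo-tet, trans-diaxial opening through the half-chair with C8–O pseudo-equatorial), so C11 ends cis to C8–O and trans to C6–O; the released C6 alkoxide is reprotonated at once by DBU-H+, which keeps it away from phosphorus and from the lactone carbonyl; the usual 5-(enolendo) restriction should not bite because the carbanion can twist out of conjugation with the in-ring ester carbonyl while the exocyclic phosphoryl group still stabilises it; the closest known reaction types are the intramolecular Michael closure of 4-(phosphonoacetoxy)cycloalkenones to cis-fused α-phosphono-γ-lactones and the intermolecular opening of epoxides by phosphonoacetate carbanions.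

Step 14
Reactants: 20 oxy-Cope precursor
Product: 23 seco-eudesmane aldehyde: 4S side chain CH(CH3)CH2CH2CHO on C5, tetrasubstituted C5=C10 alkene, C6–OH β, cis-fused α-phosphono lactone, via tripotassium salt of the precursor 21 (not isolated), via tripotassium enolate 22 (not isolated)
Conditions: KH (5 equiv), 18-crown-6 (5 equiv), THF, 0 °C to rt; cannulation into AcOH/THF at −78 °C
Reagents that add atoms: none
Why: KH ionises first the phosphonate CH and then both hydroxyls, and the crown-ether-separated potassium alkoxide on C1 weakens the adjoining C1–C10 σ bond, so that C3=C2–C1–C10–C5=C4 reorganises in one concerted, charge-accelerated [3,3] shift: C1–C10 breaks, C3–C4 forms, and the π bonds reappear as the C5=C10 ring alkene and the C1=C2 enolate, which gives the aldehyde on quench. The closest known reaction type is the anionic oxy-Cope rearrangement of open-chain 1,5-dien-3-ols with 1,3-chirality transfer, in particular of 1-(2-alkylidenecycloalkyl)allyl alcohols. Since the event only transposes a three-carbon chain and forms no ring, the question of a closure mode does not arise; the six-centre transition state merely demands the ring conformer in which C1 is axial and parallel to the ethylidene π orbitals. The one new stereocentre, C4, is governed by C10 and by the alkene geometry: C1 departs from the α face, C3 must bond to that same face of C4, and with CH3-15 syn to C6 (pseudo-equatorial in the transition state) the outcome is 4S for either C1 epimer and for chair or boat, because C3 carries two hydrogens. The step needs bonding on one face of C4 and rearrangement in preference to retro-ene cleavage, heterolysis, acyl transfer or carbon-to-oxygen phosphoryl migration; suprafaciality secures the first, the alkoxide has no hydroxyl proton for a retro-ene process, heterolysis would have to expel a plain alkyl-substituted allyl anion, and excess base keeps the phosphono lactone as a delocalised carbanion that neither alkoxide can attack. The shift is pulled forward by three gains (an enolate replaces an alkoxide, the congested C10 becomes planar, the ring alkene ends up tetrasubstituted), and inverse addition to cold acetic acid protonates all three anionic sites before the phosphonate carbanion can condense with the liberated aldehyde.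

Step 15
Reactants: 23 seco-eudesmane aldehyde
Product: 24 diol: C1–OH (primary) and C6–OH β on the α-phosphono lactone, 4S
Conditions: NaBH4, MeOH/THF, −40 °C
Reagents that add atoms: none
Why: Chemoselective borohydride reduction of the aldehyde at low temperature, far faster than attack on the lactone or any base-induced phosphonate condensation.

Step 16
Reactants: 24 diol; 25 isobutyric anhydride
Product: 26 bis-isobutyrate α-phosphono lactone (C1–O and C6–O β acylated, 4S)
Conditions: Et3N, 4-dimethylaminopyridine (20 mol %), CH2Cl2, rt
Reagents that add atoms: isobutyric anhydride 25, CC(C)C(=O)OC(=O)C(C)C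
Why: Nucleophile-catalysed acylation esterifies the primary C1–OH and the secondary allylic C6–OH with retention at C6, and triethylamine is too weak to ionise the phosphono lactone.

Step 17
Reactants: 26 bis-isobutyrate α-phosphono lactone
Product: 27 target CNP0509808.1, (3aR,4S,7aR)-6-methyl-3-methylidene-5-[(2S)-5-(2-methylpropanoyloxy)pentan-2-yl]-2-oxo-2,3,3a,4,7,7a-hexahydro-1-benzofuran-4-yl 2-methylpropanoate
Conditions: 37 % aq. HCHO, K2CO3, THF, 0 °C to rt
Reagents that add atoms: formaldehyde, C=O
Why: Horner–Wadsworth–Emmons methylenation: carbonate ionises the α-phosphono lactone, and addition to formaldehyde with loss of diethyl phosphate gives C11=C13, which erases the C11 mixture while the hindered isobutyrates survive the brief mild base.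

Compound list
1 | methacrolein | C=C(C)C=O | starting material
2 | buta-1,3-diene | C=CC=C | starting material
3 | (R)-1-methylcyclohex-3-ene-1-carbaldehyde | O=C[C@@]1(C)CC=CCC1 | intermediate
4 | (R)-1-methylcyclohex-3-ene-1-carboxylic acid | OC(=O)[C@@]1(C)CC=CCC1 | intermediate
5 | (1R,4R,5R)-4-iodo-1-methyl-6-oxabicyclo[3.2.1]octan-7-one | O=C1O[C@@H]2C[C@@]1(C)CC[C@H]2I | intermediate
6 | (1R,5R)-1-methyl-6-oxabicyclo[3.2.1]oct-3-en-7-one | O=C1O[C@@H]2C[C@@]1(C)CC=C2 | intermediate
7 | 2-hydroxy-1-methyl-6-oxabicyclo[3.2.1]oct-3-en-7-one (C5–OH β expected) | O=C1O[C@@H]2C[C@@]1(C)[C@@H](O)C=C2 | intermediate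
8 | (1S,5R)-1-methyl-6-oxabicyclo[3.2.1]oct-3-ene-2,7-dione | O=C1O[C@@H]2C[C@@]1(C)C(=O)C=C2 | intermediate
9 | bridged epoxy keto lactone (C6–C7 oxirane β) | O=C1O[C@@H]2C[C@@]1(C)C(=O)[C@H]3O[C@@H]23 | intermediate
10 | ethylmagnesium bromide | CC[Mg]Br | starting material
11 | bridged epoxy lactone with tertiary C5 ethyl carbinol (C5 undefined) | O=C1O[C@@H]2C[C@@]1(C)C(O)(CC)[C@H]3O[C@@H]23 | intermediate
12 | triethylammonium salt of the C5 N-(methoxycarbonyl)sulfamate ester (not isolated) | CC[NH+](CC)CC.O=C1O[C@@H]2C[C@@]1(C)C(CC)(OS(=O)(=O)[N-]C(=O)OC)[C@H]3O[C@@H]23 | intermediate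
13 | bridged (Z)-ethylidene epoxy lactone | O=C1O[C@@H]2C[C@@]1(C)/C(=C/C)[C@H]3O[C@@H]23 | intermediate
14 | bridged (Z)-ethylidene epoxy lactol (anomers) | OC1O[C@@H]2C[C@@]1(C)/C(=C/C)[C@H]3O[C@@H]23 | intermediate
15 | vinylmagnesium bromide | C=C[Mg]Br | starting material
16 | ring-opened C1 aldehyde as its O8 bromomagnesium alkoxide (not isolated) | O=C[C@@]1(C)C[C@@H](O[Mg]Br)[C@@H]2O[C@@H]2/C1=C\C | intermediate
17 | epoxy diol (C1 epimers) | C=CC(O)[C@@]1(C)C[C@@H](O)[C@@H]2O[C@@H]2/C1=C\C | intermediate
18 | diethylphosphonoacetic acid | OC(=O)CP(=O)(OCC)OCC | starting material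
19 | C8 phosphonoacetate of the epoxy diol | C=CC(O)[C@@]1(C)C[C@@H](OC(=O)CP(=O)(OCC)OCC)[C@@H]2O[C@@H]2/C1=C\C | intermediate
20 | oxy-Cope precursor, cis-fused α-phosphono lactone with C6–OH β | C=CC(O)[C@@]1(C)C[C@H]2OC(=O)C(P(=O)(OCC)OCC)[C@H]2[C@H](O)/C1=C\C | intermediate
21 | tripotassium salt of 20 (not isolated) | [K+].[K+].[K+].C=CC([O-])[C@@]1(C)C[C@H]2OC(=O)[C-](P(=O)(OCC)OCC)[C@H]2[C@H]([O-])/C1=C\C | intermediate
22 | tripotassium C1=C2 enolate after the shift (not isolated) | [K+].[K+].[K+].[O-]C=CC[C@H](C)C1=C(C)C[C@H]2OC(=O)[C-](P(=O)(OCC)OCC)[C@H]2[C@@H]1[O-] | intermediate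
23 | seco-eudesmane aldehyde (4S) | O=CCC[C@H](C)C1=C(C)C[C@H]2OC(=O)C(P(=O)(OCC)OCC)[C@H]2[C@@H]1O | intermediate
24 | C1,C6 diol | OCCC[C@H](C)C1=C(C)C[C@H]2OC(=O)C(P(=O)(OCC)OCC)[C@H]2[C@@H]1O | intermediate
25 | isobutyric anhydride | CC(C)C(=O)OC(=O)C(C)C | starting material
26 | bis-isobutyrate α-phosphono lactone | CC(C)C(=O)OCCC[C@H](C)C1=C(C)C[C@H]2OC(=O)C(P(=O)(OCC)OCC)[C@H]2[C@@H]1OC(=O)C(C)C | intermediate
27 | CNP0509808.1 | C=C1C(=O)O[C@@H]2CC(C)=C([C@@H](C)CCCOC(=O)C(C)C)[C@@H](OC(=O)C(C)C)[C@H]12 | target

Total step count: 17. Longest linear sequence: 17 steps (from 1 and 2 to 27).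

Steps most likely to fail

Step 13 (proposed method).
- Risk: the ring closure may be slow, because the carbanion has to give up conjugation with the ester carbonyl to reach the rear of the C7–O bond. A slow closure leaves room for opening of the oxirane at the allylic carbon C6, for migration of the phosphonoacetyl group to C1–OH, or for later drift of the lactone from O8 to O6.
- Fallback (known chemistry only, sets out from 17 and returns at 20): the C7–C11 bond is delivered from aluminium and the lactone is closed through its C–O bond instead. Epoxy diol 17 is treated with excess diethyl(ethoxyethynyl)alane, Et2AlC≡COEt (from ethoxyacetylene, n-BuLi and Et2AlCl), in toluene at 0 °C. The aluminium alkoxide formed at O8 hands the alkynyl group to adjacent C7 on the α face, which should give the ynol ether triol F1. Catalytic p-toluenesulfonic acid in wet THF hydrates the ynol ether, and the gauche C8–OH, rather than the antiperiplanar C6–OH, captures the acyl carbon to give the cis-fused hydroxy lactone F2. Et3SiOSO2CF3 with 2,6-lutidine masks both carbinols as the bis(triethylsilyl) ether F3. LiN(i-Pr)2 followed by ClP(O)(OEt)2 gives the ketene acetal phosphate F4. A further charge of LiN(i-Pr)2 rearranges it by the 1,3 oxygen-to-carbon phosphoryl shift to the silylated α-phosphono lactone F5, and HF·pyridine then releases 20.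

Step 14 (key step).
- Risk: the trianion may be poorly soluble or may decay before it rearranges. The reactive conformer with axial C1 pushes C6–O into the plane of CH3-15 and raises the barrier. Incomplete ionisation could allow phosphoryl migration to O6 or lactone migration. An imperfect quench could let the phosphonate carbanion condense with the new aldehyde.
- Fallback (sets out from 20 and returns at 23): the same [3,3] array is rearranged without any base, as a neutral thermal siloxy-Cope reaction. Me3SiCl and imidazole in DMF convert 20 into the bis(trimethylsilyl) ether F6, in which silylation also blocks retro-ene cleavage. Heating F6 in degassed 1,2-dichlorobenzene at about 180–200 °C in a base-washed sealed tube should give the silyl enol ether F7, with the same suprafacial transfer to 4S. Brief treatment with citric acid in aqueous methanol at 0 °C then cleaves both silyl groups to give 23.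

Step 9.
- Risk: the tertiary sulfamate may ionise instead of eliminating through the cyclic transition state. That would erode the alkene geometry and could draw the neighbouring oxirane into rearrangement, and any (E)-isomer would end as the C4 epimer after the key step.
- Fallback (sets out from 9 and returns at 13): the geometry is fixed by stereospecific Peterson elimination rather than by conformational bias. Ketone 9 is treated with 1-(trimethylsilyl)ethylmagnesium chloride and CeCl3 in THF at −78 °C to give the β-hydroxysilane F8 as two C4 epimers, which are separated. The epimer whose syn elimination leads to the (Z)-alkene is treated with KH in THF at 0 °C, and the other is taken through the anti elimination with BF3·OEt2 in CH2Cl2 at −78 °C, so both converge on 13.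

Further compounds
F1 | step 13 | ynol ether triol (C7α ethoxyethynyl, C6–OH β, C8–OH α, C1–OH) | C=CC(O)[C@@]1(C)C[C@@H](O)[C@@H](C#COCC)[C@H](O)/C1=C\C
F2 | step 13 | cis-fused hydroxy lactone without phosphonate | C=CC(O)[C@@]1(C)C[C@H]2OC(=O)C[C@H]2[C@H](O)/C1=C\C
F3 | step 13 | bis(triethylsilyl) ether of F2 | C=CC(O[Si](CC)(CC)CC)[C@@]1(C)C[C@H]2OC(=O)C[C@H]2[C@H](O[Si](CC)(CC)CC)/C1=C\C
F4 | step 13 | ketene acetal diethyl phosphate | C=CC(O[Si](CC)(CC)CC)[C@@]1(C)C[C@H]2OC(OP(=O)(OCC)OCC)=C[C@H]2[C@H](O[Si](CC)(CC)CC)/C1=C\C
F5 | step 13 | bis(triethylsilyl) ether of 20 | C=CC(O[Si](CC)(CC)CC)[C@@]1(C)C[C@H]2OC(=O)C(P(=O)(OCC)OCC)[C@H]2[C@H](O[Si](CC)(CC)CC)/C1=C\C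
F6 | step 14 | bis(trimethylsilyl) ether of 20 | C=CC(O[Si](C)(C)C)[C@@]1(C)C[C@H]2OC(=O)C(P(=O)(OCC)OCC)[C@H]2[C@H](O[Si](C)(C)C)/C1=C\C
F7 | step 14 | C1 trimethylsilyl enol ether with C6–OSiMe3 (4S) | C[Si](C)(C)OC=CC[C@H](C)C1=C(C)C[C@H]2OC(=O)C(P(=O)(OCC)OCC)[C@H]2[C@@H]1O[Si](C)(C)C
F8 | step 9 | β-hydroxysilane (C4 epimers, C5 undefined) | O=C1O[C@@H]2C[C@@]1(C)C(O)(C(C)[Si](C)(C)C)[C@H]3O[C@@H]23
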